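**Retrosynthetic overview**

- Rings are lettered A (2,4,6-trihydroxyphenyl end) to F (3,4,5-trihydroxyphenyl end). The strategy rests on ring C, whose six carbons carry three contiguous hydroxyls (C1–C3), two neighbouring aryl ether oxygens (C4–O–ring D and C5–O–ring B) and one hydrogen (C6). This is the reduced form of a 3-alkoxy-4,5-bis(aryloxy)-ortho-benzoquinone.
- Disconnection 1: both aryl–oxygen bonds of ring C (C5–O to ring B, C4–O to ring D) are cut at the quinone oxidation level. This gives 4,5,6-tribromo-3-methoxy-1,2-benzoquinone, the AB phenol and the DEF phenol, the two phenols being delivered as silyl ethers.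
- Disconnection 2: the A–O–B, E–O–F and D–O–E ethers come from copper-catalysed couplings of phenols with formyl-activated aryl bromides, each followed by Baeyer–Villiger conversion of CHO into OH.
- No ring is formed in the route; all six benzene rings are bought. Order of joining: E–F, then D; A–B; then AB and DEF onto ring C.
- End game: quinone reduction, removal of the C6 bromine and cleavage of the fourteen methyl ethers.

Key step: step 16

Remark on the chemistry: the target has no stereocentre. Ring C is numbered as in the quinone (C1 and C2 the carbonyl carbons, C3 the methoxy carbon, C4 and C5 the two aryloxy carbons, C6 the carbon that ends as C–H). Compound 8 is used twice (steps 5 and 13).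

**Ring C hub**

Step 1
Reactants: 1 3-methoxycatechol
Product: 2 3,4,5-tribromo-6-methoxybenzene-1,2-diol
Conditions: Br2 (3.1 equiv), AcOH/CHCl3, 0 °C to rt
Reagents that add atoms: bromine, BrBr
Why: Electrophilic aromatic bromination; each of the three free positions is ortho or para to a hydroxyl or methoxy group, so three equivalents of bromine should fill all of them.

Step 2
Reactants: 2 3,4,5-tribromo-6-methoxybenzene-1,2-diol
Product: 3 4,5,6-tribromo-3-methoxycyclohexa-3,5-diene-1,2-dione (4,5,6-tribromo-3-methoxy-1,2-benzoquinone)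
Conditions: PhI(OAc)2 (1.05 equiv), CH2Cl2, 0 °C, dark
Reagents that add atoms: none
Why: Two-electron oxidation of a catechol to the ortho-quinone by a trivalent iodine reagent under non-aqueous, non-nucleophilic conditions, which should leave the methoxy group untouched.

**AB dimer**

Step 3
Reactants: 4 syringaldehyde
Product: 5 4-(benzyloxy)-3,5-dimethoxybenzaldehyde
Conditions: BnBr, K2CO3, DMF, 60 °C
Reagents that add atoms: benzyl bromide, BrCc1ccccc1
Why: Williamson ether synthesis; the benzyl group masks the ring B oxygen that later attacks the quinone.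

Step 4
Reactants: 5 4-(benzyloxy)-3,5-dimethoxybenzaldehyde
Product: 7 4-(benzyloxy)-3,5-dimethoxyphenol, via aryl formate 6 (not isolated)
Conditions: mCPBA, CH2Cl2, 0 °C to rt; aq NaHCO3 wash; then K2CO3 (cat.), MeOH, rt
Reagents that add atoms: 3-chloroperbenzoic acid (mCPBA), OOC(=O)c1cccc(Cl)c1
Why: Baeyer–Villiger oxidation of an electron-rich benzaldehyde (Dakin-type aryl migration) gives the aryl formate, which base-catalysed methanolysis should convert into the phenol.

Step 5
Reactants: 7 4-(benzyloxy)-3,5-dimethoxyphenol; 8 4-bromo-3,5-dimethoxybenzaldehyde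
Product: 9 4-[4-(benzyloxy)-3,5-dimethoxyphenoxy]-3,5-dimethoxybenzaldehyde
Conditions: CuI (10 mol %), picolinic acid (20 mol %), K3PO4, DMSO, 90 °C
Reagents that add atoms: none
Why: Ullmann-type diaryl ether coupling under copper catalysis; the bromide is activated by the para formyl group, the picolinate ligand suits ortho-substituted halides and the phenol is unhindered.

Step 6
Reactants: 9 4-[4-(benzyloxy)-3,5-dimethoxyphenoxy]-3,5-dimethoxybenzaldehyde
Product: 11 4-[4-(benzyloxy)-3,5-dimethoxyphenoxy]-3,5-dimethoxyphenol, via aryl formate 10 (not isolated)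
Conditions: mCPBA, CH2Cl2, 0 °C to rt; aq NaHCO3 wash; then K2CO3 (cat.), MeOH, rt
Reagents that add atoms: 3-chloroperbenzoic acid (mCPBA), OOC(=O)c1cccc(Cl)c1
Why: Baeyer–Villiger oxidation with migration of the para-aryloxy-substituted aryl group, then formate methanolysis; the aldehyde should react faster than the electron-rich rings are attacked at 0 °C.

Step 7
Reactants: 11 4-[4-(benzyloxy)-3,5-dimethoxyphenoxy]-3,5-dimethoxyphenol
Product: 12 2-(benzyloxy)-1,3-dimethoxy-5-(2,4,6-trimethoxyphenoxy)benzene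
Conditions: MeI, K2CO3, acetone, reflux
Reagents that add atoms: iodomethane, CI
Why: Williamson O-methylation of the unhindered phenol completes the 2,4,6-trimethoxy pattern of ring A.

Step 8
Reactants: 12 2-(benzyloxy)-1,3-dimethoxy-5-(2,4,6-trimethoxyphenoxy)benzene
Product: 13 2,6-dimethoxy-4-(2,4,6-trimethoxyphenoxy)phenol (AB dimer phenol)
Conditions: H2 (1 atm), 10% Pd/C, EtOAc/MeOH, rt
Reagents that add atoms: none
Why: Hydrogenolysis of the benzyl ether over palladium; methyl and diaryl ethers are inert under these conditions.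

Step 9
Reactants: 13 2,6-dimethoxy-4-(2,4,6-trimethoxyphenoxy)phenol
Product: 14 tert-butyl[2,6-dimethoxy-4-(2,4,6-trimethoxyphenoxy)phenoxy]dimethylsilane (AB silyl ether)
Conditions: TBSCl, imidazole, DMF, 40 °C
Reagents that add atoms: tert-butyldimethylsilyl chloride, CC(C)(C)[Si](C)(C)Cl
Why: Imidazole-promoted silylation of the phenol; the silyl ether is not oxidised by the quinone and releases the phenoxide only when fluoride is added.

**DEF trimer**

Step 10
Reactants: 15 3,4,5-trimethoxybenzaldehyde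
Product: 16 2-bromo-3,4,5-trimethoxybenzaldehyde
Conditions: NBS, CHCl3, reflux
Reagents that add atoms: N-bromosuccinimide, O=C1CCC(=O)N1Br
Why: Electrophilic aromatic bromination at C2, which is ortho and para to methoxy groups; the formyl group and the first bromine should stop the reaction at monobromination.

Step 11
Reactants: 16 2-bromo-3,4,5-trimethoxybenzaldehyde; 17 3,4,5-trimethoxyphenol
Product: 18 3,4,5-trimethoxy-2-(3,4,5-trimethoxyphenoxy)benzaldehyde
Conditions: CuI (10 mol %), picolinic acid (20 mol %), K3PO4, DMSO, 90 °C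
Reagents that add atoms: none
Why: Ullmann-type diaryl ether coupling; the bromide is activated by the ortho formyl group and the phenol is unhindered.

Step 12
Reactants: 18 3,4,5-trimethoxy-2-(3,4,5-trimethoxyphenoxy)benzaldehyde
Product: 20 3,4,5-trimethoxy-2-(3,4,5-trimethoxyphenoxy)phenol (EF phenol), via aryl formate 19 (not isolated)
Conditions: mCPBA, CH2Cl2, 0 °C to rt; aq NaHCO3 wash; then K2CO3 (cat.), MeOH, rt
Reagents that add atoms: 3-chloroperbenzoic acid (mCPBA), OOC(=O)c1cccc(Cl)c1
Why: Baeyer–Villiger oxidation with migration of the aryl group that carries ortho-aryloxy and para-methoxy donors, then formate methanolysis.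

Step 13
Reactants: 20 3,4,5-trimethoxy-2-(3,4,5-trimethoxyphenoxy)phenol; 8 4-bromo-3,5-dimethoxybenzaldehyde
Product: 21 3,5-dimethoxy-4-[3,4,5-trimethoxy-2-(3,4,5-trimethoxyphenoxy)phenoxy]benzaldehyde
Conditions: CuI (20 mol %), picolinic acid (40 mol %), K3PO4, DMSO, 100 °C
Reagents that add atoms: none
Why: Ullmann-type coupling of an ortho-substituted phenol with a doubly ortho-substituted but para-formyl-activated bromide, the hindered case for which the picolinic acid ligand system is chosen, here with higher loading and temperature.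

Step 14
Reactants: 21 3,5-dimethoxy-4-[3,4,5-trimethoxy-2-(3,4,5-trimethoxyphenoxy)phenoxy]benzaldehyde
Product: 23 3,5-dimethoxy-4-[3,4,5-trimethoxy-2-(3,4,5-trimethoxyphenoxy)phenoxy]phenol (DEF trimer phenol), via aryl formate 22 (not isolated)
Conditions: mCPBA, CH2Cl2, 0 °C to rt; aq NaHCO3 wash; then K2CO3 (cat.), MeOH, rt
Reagents that add atoms: 3-chloroperbenzoic acid (mCPBA), OOC(=O)c1cccc(Cl)c1
Why: Baeyer–Villiger oxidation with migration of the para-aryloxy-substituted aryl group, then formate methanolysis, which places the free hydroxyl on the unhindered carbon of ring D.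

Step 15
Reactants: 23 3,5-dimethoxy-4-[3,4,5-trimethoxy-2-(3,4,5-trimethoxyphenoxy)phenoxy]phenol
Product: 24 tert-butyl{3,5-dimethoxy-4-[3,4,5-trimethoxy-2-(3,4,5-trimethoxyphenoxy)phenoxy]phenoxy}dimethylsilane (DEF silyl ether)
Conditions: TBSCl, imidazole, DMF, rt
Reagents that add atoms: tert-butyldimethylsilyl chloride, CC(C)(C)[Si](C)(C)Cl
Why: Imidazole-promoted silylation of an unhindered phenol, giving a storable phenoxide precursor that can be dosed exactly in the key step.

**Three-component union and end game**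

Step 16
Reactants: 3 4,5,6-tribromo-3-methoxy-1,2-benzoquinone; 14 AB silyl ether; 24 DEF silyl ether
Product: 26 6-bromo-5-[2,6-dimethoxy-4-(2,4,6-trimethoxyphenoxy)phenoxy]-4-{3,5-dimethoxy-4-[3,4,5-trimethoxy-2-(3,4,5-trimethoxyphenoxy)phenoxy]phenoxy}-3-methoxycyclohexa-3,5-diene-1,2-dione (hexamer with ring C as bromo ortho-quinone), via 5-aryloxy-4,6-dibromoquinone 25 (not isolated)
Conditions: 3 and 14 (1.0 equiv each), n-Bu4N[Ph3SiF2] (1.0 equiv, slow addition), THF, −78 °C, argon, dark; then 24 (1.05 equiv), n-Bu4N[Ph3SiF2] (1.05 equiv), −78 to −20 °C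
Reagents that add atoms: none
Why: Fluoride from the silicate cleaves the Si–O bond of 14 and releases a small stationary amount of the ring B phenoxide, which adds in conjugate fashion to C5 of 3 (the β-carbon of the C1=O/C6=C5 enone), and the resulting enolate expels bromide (addition–elimination, vinylic substitution) to give 25; the same sequence with 24 then replaces the bromide at C4. The closest known reaction type is the displacement of the 4- and 5-halogens of tetrahalo-ortho-benzoquinones by alkoxides and aryloxides, and the use of two different phenoxides one after the other extends it. No ring is closed and no stereocentre is formed. The selectivity needed is site order: the 3-methoxy group makes C3=C4 an enol ether and feeds electron density into C4, so C5 is the more electrophilic carbon and should be taken first by the doubly ortho-substituted ring B phenoxide, which is too hindered to go on to the deactivated C4 between the methoxy group and the new aryloxy group, whereas the ring D phenoxide with free ortho positions can; C3 and C6 are α-carbons and do not undergo addition–elimination. Low temperature, exact 1:1 stoichiometry in the first stage, the absence of free phenol and the slow fluoride-triggered release are meant to hold back electron transfer from phenoxide to quinone, and the tetrabutylammonium counter-ion in an aprotic medium should favour attack through oxygen over the ortho carbons of ring D. Loss of bromide is irreversible, which should disfavour exchange of the aryloxy group already placed at C5.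

Step 17
Reactants: 26 hexamer with ring C as bromo ortho-quinone
Product: 28 5-[2,6-dimethoxy-4-(2,4,6-trimethoxyphenoxy)phenoxy]-4-{3,5-dimethoxy-4-[3,4,5-trimethoxy-2-(3,4,5-trimethoxyphenoxy)phenoxy]phenoxy}-3-methoxybenzene-1,2-diol, via bromocatechol 27 (not isolated)
Conditions: H2 (1–3 atm), 10% Pd/C, Et3N (2 equiv), EtOAc/MeOH, rt; filtration under argon
Reagents that add atoms: none
Why: Catalytic hydrogenation reduces the quinone to the catechol at once and then hydrogenolyses the aryl C–Br bond with triethylamine taking up HBr, while diaryl and methyl ethers are stable.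

Step 18
Reactants: 28 catechol hexamer with fourteen methyl ethers
Product: 29 CNP0114537.0 (target, sixteen free hydroxyls)
Conditions: BBr3 (excess), CH2Cl2, −78 °C to rt; ice-water quench; Sephadex LH-20 under argon
Reagents that add atoms: none
Why: Lewis acid-mediated cleavage of aryl methyl ethers (bromide attacks the methyl group of the boron-complexed ether), a reaction that normally leaves diaryl ether bonds intact.

**Compound list**

1 | 3-methoxycatechol | COc1cccc(O)c1O | starting material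
2 | 3,4,5-tribromo-6-methoxybenzene-1,2-diol | COc1c(O)c(O)c(Br)c(Br)c1Br | intermediate
3 | 4,5,6-tribromo-3-methoxycyclohexa-3,5-diene-1,2-dione | O=C1C(=O)C(OC)=C(Br)C(Br)=C1Br | intermediate
4 | syringaldehyde | COc1cc(C=O)cc(OC)c1O | starting material
5 | 4-(benzyloxy)-3,5-dimethoxybenzaldehyde | COc1cc(C=O)cc(OC)c1OCc1ccccc1 | intermediate
6 | 4-(benzyloxy)-3,5-dimethoxyphenyl formate | COc1cc(OC=O)cc(OC)c1OCc1ccccc1 | intermediate (not isolated)
7 | 4-(benzyloxy)-3,5-dimethoxyphenol | COc1cc(O)cc(OC)c1OCc1ccccc1 | intermediate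
8 | 4-bromo-3,5-dimethoxybenzaldehyde | COc1cc(C=O)cc(OC)c1Br | starting material
9 | 4-[4-(benzyloxy)-3,5-dimethoxyphenoxy]-3,5-dimethoxybenzaldehyde | COc1cc(C=O)cc(OC)c1Oc1cc(OC)c(OCc2ccccc2)c(OC)c1 | intermediate
10 | 4-[4-(benzyloxy)-3,5-dimethoxyphenoxy]-3,5-dimethoxyphenyl formate | COc1cc(OC=O)cc(OC)c1Oc1cc(OC)c(OCc2ccccc2)c(OC)c1 | intermediate (not isolated)
11 | 4-[4-(benzyloxy)-3,5-dimethoxyphenoxy]-3,5-dimethoxyphenol | COc1cc(O)cc(OC)c1Oc1cc(OC)c(OCc2ccccc2)c(OC)c1 | intermediate
12 | 2-(benzyloxy)-1,3-dimethoxy-5-(2,4,6-trimethoxyphenoxy)benzene | COc1cc(OC)c(Oc2cc(OC)c(OCc3ccccc3)c(OC)c2)c(OC)c1 | intermediate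
13 | 2,6-dimethoxy-4-(2,4,6-trimethoxyphenoxy)phenol (AB dimer phenol) | COc1cc(OC)c(Oc2cc(OC)c(O)c(OC)c2)c(OC)c1 | intermediate
14 | tert-butyl[2,6-dimethoxy-4-(2,4,6-trimethoxyphenoxy)phenoxy]dimethylsilane | COc1cc(OC)c(Oc2cc(OC)c(O[Si](C)(C)C(C)(C)C)c(OC)c2)c(OC)c1 | intermediate
15 | 3,4,5-trimethoxybenzaldehyde | COc1cc(C=O)cc(OC)c1OC | starting material
16 | 2-bromo-3,4,5-trimethoxybenzaldehyde | COc1cc(C=O)c(Br)c(OC)c1OC | intermediate
17 | 3,4,5-trimethoxyphenol | COc1cc(O)cc(OC)c1OC | starting material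
18 | 3,4,5-trimethoxy-2-(3,4,5-trimethoxyphenoxy)benzaldehyde | COc1cc(Oc2c(C=O)cc(OC)c(OC)c2OC)cc(OC)c1OC | intermediate
19 | 3,4,5-trimethoxy-2-(3,4,5-trimethoxyphenoxy)phenyl formate | COc1cc(Oc2c(OC=O)cc(OC)c(OC)c2OC)cc(OC)c1OC | intermediate (not isolated)
20 | 3,4,5-trimethoxy-2-(3,4,5-trimethoxyphenoxy)phenol (EF phenol) | COc1cc(Oc2c(O)cc(OC)c(OC)c2OC)cc(OC)c1OC | intermediate
21 | 3,5-dimethoxy-4-[3,4,5-trimethoxy-2-(3,4,5-trimethoxyphenoxy)phenoxy]benzaldehyde | COc1cc(C=O)cc(OC)c1Oc1cc(OC)c(OC)c(OC)c1Oc1cc(OC)c(OC)c(OC)c1 | intermediate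
22 | 3,5-dimethoxy-4-[3,4,5-trimethoxy-2-(3,4,5-trimethoxyphenoxy)phenoxy]phenyl formate | COc1cc(OC=O)cc(OC)c1Oc1cc(OC)c(OC)c(OC)c1Oc1cc(OC)c(OC)c(OC)c1 | intermediate (not isolated)
23 | 3,5-dimethoxy-4-[3,4,5-trimethoxy-2-(3,4,5-trimethoxyphenoxy)phenoxy]phenol (DEF trimer phenol) | COc1cc(O)cc(OC)c1Oc1cc(OC)c(OC)c(OC)c1Oc1cc(OC)c(OC)c(OC)c1 | intermediate
24 | tert-butyl{3,5-dimethoxy-4-[3,4,5-trimethoxy-2-(3,4,5-trimethoxyphenoxy)phenoxy]phenoxy}dimethylsilane | COc1cc(O[Si](C)(C)C(C)(C)C)cc(OC)c1Oc1cc(OC)c(OC)c(OC)c1Oc1cc(OC)c(OC)c(OC)c1 | intermediate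
25 | 4,6-dibromo-5-[2,6-dimethoxy-4-(2,4,6-trimethoxyphenoxy)phenoxy]-3-methoxycyclohexa-3,5-diene-1,2-dione | O=C1C(=O)C(OC)=C(Br)C(Oc2c(OC)cc(Oc3c(OC)cc(OC)cc3OC)cc2OC)=C1Br | intermediate (not isolated)
26 | 6-bromo-5-[2,6-dimethoxy-4-(2,4,6-trimethoxyphenoxy)phenoxy]-4-{3,5-dimethoxy-4-[3,4,5-trimethoxy-2-(3,4,5-trimethoxyphenoxy)phenoxy]phenoxy}-3-methoxycyclohexa-3,5-diene-1,2-dione | O=C1C(=O)C(OC)=C(Oc2cc(OC)c(Oc3cc(OC)c(OC)c(OC)c3Oc3cc(OC)c(OC)c(OC)c3)c(OC)c2)C(Oc2c(OC)cc(Oc3c(OC)cc(OC)cc3OC)cc2OC)=C1Br | intermediate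
27 | 6-bromo-5-[2,6-dimethoxy-4-(2,4,6-trimethoxyphenoxy)phenoxy]-4-{3,5-dimethoxy-4-[3,4,5-trimethoxy-2-(3,4,5-trimethoxyphenoxy)phenoxy]phenoxy}-3-methoxybenzene-1,2-diol | COc1c(O)c(O)c(Br)c(Oc2c(OC)cc(Oc3c(OC)cc(OC)cc3OC)cc2OC)c1Oc1cc(OC)c(Oc2cc(OC)c(OC)c(OC)c2Oc2cc(OC)c(OC)c(OC)c2)c(OC)c1 | intermediate (not isolated)
28 | 5-[2,6-dimethoxy-4-(2,4,6-trimethoxyphenoxy)phenoxy]-4-{3,5-dimethoxy-4-[3,4,5-trimethoxy-2-(3,4,5-trimethoxyphenoxy)phenoxy]phenoxy}-3-methoxybenzene-1,2-diol | COc1c(O)c(O)cc(Oc2c(OC)cc(Oc3c(OC)cc(OC)cc3OC)cc2OC)c1Oc1cc(OC)c(Oc2cc(OC)c(OC)c(OC)c2Oc2cc(OC)c(OC)c(OC)c2)c(OC)c1 | intermediate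
29 | CNP0114537.0 | Oc1cc(O)c(Oc2cc(O)c(Oc3cc(O)c(O)c(O)c3Oc3cc(O)c(Oc4cc(O)c(O)c(O)c4Oc4cc(O)c(O)c(O)c4)c(O)c3)c(O)c2)c(O)c1 | target

**Totals**

Total step count: 18.
Longest linear sequence: 10 steps (steps 3–9, then 16–18, from syringaldehyde).

**Steps most likely to fail**

Step 16. Three processes may defeat the union.
- Electron transfer from the electron-rich phenoxides to the quinone may outrun addition, giving phenoxyl radical coupling and semiquinone.
- The ring D phenoxide may attack through an ortho carbon instead of oxygen.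
- The site order may be lost, either by first attack at C4 or by ipso exchange of the ring B aryloxy group at C5 during the second stage.

The fallback uses known reaction types only, sets out from 23 and comes back to the route at 29. Ring C is grown onto the DEF phenol by the bromobenzaldehyde coupling and Baeyer–Villiger sequence already used for ring E, and rings B and A are then added one at a time with 8. Phenol 23 is coupled with 16 (CuI, picolinic acid, K3PO4, DMSO, 100 °C) to the CDEF aldehyde F1. mCPBA in CH2Cl2 should give the CDEF aryl formate F2, and K2CO3 in MeOH the CDEF phenol F3, whose hydroxyl sits on the ring C carbon next to the C–H. Coupling of F3 with 8 under the same copper conditions gives the BCDEF aldehyde F4, which is oxidised to the BCDEF aryl formate F5 and methanolysed to the BCDEF phenol F6. A third coupling with 8 gives the ABCDEF aldehyde F7, then the ABCDEF aryl formate F8 and the hexamer phenol F9, which carries fifteen methyl ethers and a free hydroxyl at C4 of ring A. BBr3 in CH2Cl2 then cleaves the fifteen methyl ethers of F9 and gives 29 directly, since ring A needs a hydroxyl at that position. This sequence is longer and linear, but each ether bond is placed without any question of site.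

Step 18. The cleavage of fourteen methyl ethers may stop short, the HBr formed may cut diaryl ether bonds at the most electron-rich rings, and the free pyrogallol units may oxidise in air during isolation. The fallback sets out from 28 and comes back at 29, and it changes the way the product is secured. After the ether cleavage the solvent is removed and the crude polyphenol is acetylated in the same flask (Ac2O, pyridine, DMAP) to the hexadecaacetate F10. F10 is stable to air and can be purified on silica, where under-demethylated material is separated and can be resubmitted. Acid-catalysed methanolysis under argon (AcCl cat., MeOH, rt) then releases 29 with methyl acetate as the only co-product, so evaporation suffices.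

Step 17. Hydrogenolysis of the C6–Br bond, shielded between a hydroxyl and a bulky aryloxy group, may be incomplete; bromide may slow the catalyst; and the electron-rich catechol may re-oxidise to the quinone during work-up. The fallback sets out from 26 and comes back at 29, separating the reduction from the bromine removal and capping the catechol. Na2S2O4 in EtOAc/water reduces 26 to the bromocatechol 27, which is now isolated. MeI and K2CO3 in DMF under argon give the bromo hexadecamethyl ether F11. Bromine–lithium exchange (n-BuLi, THF, −78 °C) followed by MeOH quench gives the hexadecamethyl ether F12, an air-stable compound that can be purified. BBr3 in CH2Cl2 then cleaves all sixteen methyl ethers to 29.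

**Further compounds**

F1 | step 16 | CDEF aldehyde: 3,4,5-trimethoxy-2-{3,5-dimethoxy-4-[3,4,5-trimethoxy-2-(3,4,5-trimethoxyphenoxy)phenoxy]phenoxy}benzaldehyde | O=Cc1cc(OC)c(OC)c(OC)c1Oc1cc(OC)c(Oc2cc(OC)c(OC)c(OC)c2Oc2cc(OC)c(OC)c(OC)c2)c(OC)c1
F2 | step 16 | CDEF aryl formate: formate ester of F3 | O=COc1cc(OC)c(OC)c(OC)c1Oc1cc(OC)c(Oc2cc(OC)c(OC)c(OC)c2Oc2cc(OC)c(OC)c(OC)c2)c(OC)c1
F3 | step 16 | CDEF phenol: 3,4,5-trimethoxy-2-{3,5-dimethoxy-4-[3,4,5-trimethoxy-2-(3,4,5-trimethoxyphenoxy)phenoxy]phenoxy}phenol | Oc1cc(OC)c(OC)c(OC)c1Oc1cc(OC)c(Oc2cc(OC)c(OC)c(OC)c2Oc2cc(OC)c(OC)c(OC)c2)c(OC)c1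
F4 | step 16 | BCDEF aldehyde: 3,5-dimethoxy-4-(CDEF-oxy)benzaldehyde, ring B carrying CHO | COc1cc(C=O)cc(OC)c1Oc1cc(OC)c(OC)c(OC)c1Oc1cc(OC)c(Oc2cc(OC)c(OC)c(OC)c2Oc2cc(OC)c(OC)c(OC)c2)c(OC)c1
F5 | step 16 | BCDEF aryl formate: formate ester of F6 | COc1cc(OC=O)cc(OC)c1Oc1cc(OC)c(OC)c(OC)c1Oc1cc(OC)c(Oc2cc(OC)c(OC)c(OC)c2Oc2cc(OC)c(OC)c(OC)c2)c(OC)c1
F6 | step 16 | BCDEF phenol: 3,5-dimethoxy-4-(CDEF-oxy)phenol, free hydroxyl on ring B | COc1cc(O)cc(OC)c1Oc1cc(OC)c(OC)c(OC)c1Oc1cc(OC)c(Oc2cc(OC)c(OC)c(OC)c2Oc2cc(OC)c(OC)c(OC)c2)c(OC)c1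
F7 | step 16 | ABCDEF aldehyde: 3,5-dimethoxy-4-(BCDEF-oxy)benzaldehyde, ring A carrying CHO | COc1cc(C=O)cc(OC)c1Oc1cc(OC)c(Oc2cc(OC)c(OC)c(OC)c2Oc2cc(OC)c(Oc3cc(OC)c(OC)c(OC)c3Oc3cc(OC)c(OC)c(OC)c3)c(OC)c2)c(OC)c1
F8 | step 16 | ABCDEF aryl formate: formate ester of F9 | COc1cc(OC=O)cc(OC)c1Oc1cc(OC)c(Oc2cc(OC)c(OC)c(OC)c2Oc2cc(OC)c(Oc3cc(OC)c(OC)c(OC)c3Oc3cc(OC)c(OC)c(OC)c3)c(OC)c2)c(OC)c1
F9 | step 16 | hexamer phenol: pentadecamethyl ether of 29 with free hydroxyl at C4 of ring A | COc1cc(O)cc(OC)c1Oc1cc(OC)c(Oc2cc(OC)c(OC)c(OC)c2Oc2cc(OC)c(Oc3cc(OC)c(OC)c(OC)c3Oc3cc(OC)c(OC)c(OC)c3)c(OC)c2)c(OC)c1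
F10 | step 18 | hexadecaacetate of 29 | CC(=O)Oc1cc(OC(C)=O)c(Oc2cc(OC(C)=O)c(Oc3cc(OC(C)=O)c(OC(C)=O)c(OC(C)=O)c3Oc3cc(OC(C)=O)c(Oc4cc(OC(C)=O)c(OC(C)=O)c(OC(C)=O)c4Oc4cc(OC(C)=O)c(OC(C)=O)c(OC(C)=O)c4)c(OC(C)=O)c3)c(OC(C)=O)c2)c(OC(C)=O)c1
F11 | step 17 | bromo hexadecamethyl ether: ring C as 1-bromo-4,5,6-trimethoxy-2-(AB-oxy)-3-(DEF-oxy)benzene | COc1c(Br)c(Oc2c(OC)cc(Oc3c(OC)cc(OC)cc3OC)cc2OC)c(Oc2cc(OC)c(Oc3cc(OC)c(OC)c(OC)c3Oc3cc(OC)c(OC)c(OC)c3)c(OC)c2)c(OC)c1OC
F12 | step 17 | hexadecamethyl ether of 29 | COc1cc(Oc2c(OC)cc(Oc3c(OC)cc(OC)cc3OC)cc2OC)c(Oc2cc(OC)c(Oc3cc(OC)c(OC)c(OC)c3Oc3cc(OC)c(OC)c(OC)c3)c(OC)c2)c(OC)c1OC
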